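All runs were computed for an exercise, and the scatter is random.

A flask cannot hold more Z than its J pays for: with 0.150 M of J on 0.30 M of L, Z plus half of D is capped at 50.0% of the L charged. The midnight run reads 49.9% at its last reading with L still at 40.5%, so J is the limiting reagent of that run.

common to all: X 1.5 mM

| run | L | J | temperature | remark | time |
|---|---|---|---|---|---|
| midnight | 0.30 M | 0.15 M | 65 °C | run made earlier |  |
| spring | 0.30 M | 0.075 M | 76 °C | run made earlier |  |
| autumn | 0.30 M | 0.11 M | 65 °C | run made earlier |  |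
| teal | 0.30 M | 0.150 M (fed, over 20 min) | 70 °C | all else is in the flask from the start; the feed brings no volume worth counting | 30 min |
| ochre | 0.30 M | 0.150 M (fed, over 20 min) |  | the addition at 30 °C, then warmed to 70 °C; the feed brings no volume worth counting | 30 min |
| grey | 0.30 M (fed, over 20 min) | 0.150 M | 70 °C | all else is in the flask from the start; the feed brings no volume worth counting | 30 min |
| red | 0.30 M | 0.150 M | 70 °C | everything together at the start | 30 min |

| run | time / min | Z / % | D / % | L / % |
|---|---|---|---|---|
| midnight | 1.33 | 5.9 | 0 | 93.9 |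
| midnight | 4.00 | 17.1 | 2.1 | 81.0 |
| midnight | 6.00 | 23.8 | 3.7 | 71.9 |
| midnight | 10.0 | 34.8 | 8.2 | 57.7 |
| midnight | 15.0 | 40.7 | 14.3 | 44.1 |
| midnight | 20.0 | 40.3 | 19.1 | 40.5 |
| spring | 1.33 | 10.1 | 1.2 | 88.4 |
| spring | 4.00 | 20.3 | 6.3 | 73.2 |
| spring | 6.00 | 19.1 | 10.7 | 69.7 |
| spring | 10.0 | 16.1 | 18.3 | 65.9 |
| spring | 15.0 | 12.2 | 25.6 | 62.6 |
| spring | 20.0 | 9.6 | 30.5 | 59.6 |
| autumn | 1.33 | 6.1 | 0.3 | 93.8 |
| autumn | 4.00 | 16.4 | 2.3 | 82.1 |
| autumn | 6.00 | 22.8 | 3.7 | 74.4 |
| autumn | 10.0 | 30.1 | 8.4 | 61.6 |
| autumn | 15.0 | 29.3 | 13.5 | 56.8 |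
| autumn | 20.0 | 27.2 | 18.2 | 54.5 |

(each reading ± 0.3 percentage points)

- in percentages every species weighs as the L in it: one D counts as two

* the flask that comes out highest in share of Z in Z plus D, or "all alike" when all lie within 1.5 percentage points (teal / ochre / grey / red / all alike)
* share of Z in Z plus D at the end, teal
* share of Z in Z plus D at the end, ochre
* share of Z in Z plus D at the end, grey
* share of Z in Z plus D at the end, red

Two chemists argue from the same reading. Define the wear constant κ as the rise of D per minute divided by the product of Z and L, each as a fraction of the charge. Taken over the last 10.0 min with the middle reading, the midnight run gives 0.0607 min⁻¹ at 65 °C, and the spring run gives 0.160 min⁻¹ at 76 °C. Reading the logarithm straight across temperature gives 0.0943 min⁻¹ at 70 °C. D counts double, so Z loses half of what D gains. My own reckoning of the wear time τ is therefore 14.7 min: the minutes in which Z would lose half of itself to L held at its full charge.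

The first chemist expects the flasks to lie together. The charges and the cap are equal, and the run of 30 min is longer than τ, so the path should be forgotten. The second answers that red gets 2.04 wear times. Ochre gets 0.680 in its hot 10.0 min, because at 30 °C, on the same line far beyond the readings, τ is 495 min, much longer than the feed of 20 min.

The forecast sides with the second: “Both steps scale with L”. It gives ochre 71%, grey 58%, teal 49% and red 45%, with ochre highest.

The flasks end at ochre 71.7%, grey 57.3%, teal 49.7% and red 44.2%, so ochre is highest.

    Q → X + Z (k = 4.30 s⁻¹, Ea = 83.0 kJ mol⁻¹)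
    J + X → G (k = 16.0 M⁻¹ s⁻¹, Ea = 53.0 kJ mol⁻¹)
    L + G → Q (k = 0.890 M⁻¹ s⁻¹, Ea = 55.0 kJ mol⁻¹)
    X → E (k = 2.40 × 10⁻⁷ s⁻¹, Ea = 128 kJ mol⁻¹)
    L + Z → D (k = 0.00260 M⁻¹ s⁻¹, Ea = 85.0 kJ mol⁻¹)
    (constants at 70 °C)

In red at 4.23 min, Z is made 6.27 times faster than it is used up, yet after 2.04 wear times red holds Z 30.7% against D 38.7%. Red run at 95 °C has, on the same line beyond the readings, a τ of 1.63 min, so 18.4 wear times, and it ends at 8.84%. That is the first chemist's region: left to 300 min, red stands at 6.71% and ochre at 7.14%, which is 0.43 percentage points apart against a margin of 1.5 points.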